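**Plan**

1. Numbering: chain C1 (amide C=O) to C17 (ketal CH3), ketal oxygens O11 and O13. The retrosynthesis first cuts C3–C4 (Suzuki coupling) and C4=C5 (cross-metathesis), giving iodoacrylamide–naphthoquinone 13 and a C5–C17 polyketide.
2. The polyketide is then cut at C6–C7 and C8–C9 (two crotylborations) back to the C9–C17 bicyclic ketal 31.
3. Enabling feature: C16 is a ketal carbon carrying CH3 between O11 and O13, so it is the carbonyl carbon of an acetate on O11 and O13 is that acetate's carbonyl oxygen. The five-membered ring O13–C13–C14–C15–C16 of the 2,8-dioxabicyclo[3.2.1]octane is therefore the [3+2] adduct of a six-membered carbonyl ylide (ring O11–C11–C12–C13–O13–C16) and a two-carbon dipolarophile; cutting C13–C14 and C15–C16 removes the ethano bridge and leaves an acyclic α-acetoxy diazoketone.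
4. Helpers: C12 is carried as a ketone (it stabilises the ylide) and the ethano bridge arrives as a bis-sulfone; they are removed by methylenation, reductive desulfonylation and hydrogenation.
5. Ring order forward: the two naphthoquinone rings (Diels–Alder/aromatisation, own branch), then the ylide ring and, last, the five-membered ring in one operation.
6. Stereochemistry: C10/C11 from an Evans syn aldol; C13/C16 from cycloaddition anti to the C11 side chain; C12 from hydrogenation opposite the ethano bridge; C8/C9 and C6/C7 from Ipc2B crotylborations; 2Z from (Z)-3-iodo-2-methylacrylic acid, 4E from cross-metathesis.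

Key step: step 12

Assumption: compounds 1, 4, 10, 14, 15, 25 and both enantiomers of B-methoxydiisopinocampheylborane are taken as catalogue compounds; (+)-Ipc2BOMe denotes the enantiomer made from (−)-α-pinene and (−)-Ipc2BOMe the one made from (+)-α-pinene. The phrase "stereocentres as in 31" (or another number) refers to the SMILES of that compound.

**Route**

Step 1
Reactants: 1 di-tert-butyl 3-oxopentanedioate
Product: 2 di-tert-butyl 2-methyl-3-oxopentanedioate (racemic)
Conditions: K2CO3, MeI (1.0 equiv), acetone, rt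
Reagents that add atoms: iodomethane, CI
Why: C-alkylation of the doubly activated methylene of a β-keto diester should give the mono-methyl compound when one equivalent of MeI is used.

Step 2
Reactants: 2 di-tert-butyl 2-methyl-3-oxopentanedioate
Product: 3 tert-butyl 5-tert-butoxy-4-methyl-3,5-bis(trimethylsilyloxy)penta-2,4-dienoate
Conditions: TMSOTf (2.2 equiv), Et3N, Et2O, 0 °C, used crude
Reagents that add atoms: trimethylsilyl trifluoromethanesulfonate, C[Si](C)(C)OS(=O)(=O)C(F)(F)F
Why: Double O-silylation by soft enolisation should enolise the ketone toward the unsubstituted CH2 first and then turn the ester next to the methyl-bearing carbon into the ketene acetal, giving the 1,3-bis(silyloxy) vinylketene acetal diene.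

Step 3
Reactants: 3 bis-silyl diene; 4 2,6-dibromo-1,4-benzoquinone
Product: 6 tert-butyl 6-bromo-2,4-dihydroxy-3-methyl-5,8-dioxo-5,8-dihydronaphthalene-1-carboxylate, via Diels–Alder adduct 5 (not isolated)
Conditions: THF, −30 °C to rt; pyridine (1.1 equiv); then 1 M HCl, THF, rt
Reagents that add atoms: none
Why: Diels–Alder reaction at the bromo-substituted double bond, in which the nucleophilic ester-bearing diene terminus should bond to the unsubstituted quinone carbon and the acetal carbon to the C–Br carbon (halogen-directed regiochemistry of vinylketene acetals), followed by loss of HBr, tert-butanol and the silyl groups to aromatise the new ring.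

Step 4
Reactants: 6 bromonaphthoquinone ester
Product: 9 tert-butyl 6-amino-2,4-dihydroxy-3-methyl-5,8-dioxo-5,8-dihydronaphthalene-1-carboxylate, via azidoquinone 7 (not isolated), via azidohydroquinone 8 (not isolated)
Conditions: NaN3, DMF, 0 °C to rt; then Na2S2O4, H2O/EtOAc, rt
Reagents that add atoms: sodium azide, [Na+].[N-]=[N+]=[N-]
Why: Addition–elimination of azide at the bromine-bearing quinone carbon, then dithionite reduction to the azidohydroquinone, which should lose N2 by internal redox to give the aminoquinone with nitrogen at the former C–Br position.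

Step 5
Reactants: 9 aminoquinone ester; 10 (Z)-3-iodo-2-methylprop-2-enoic acid
Product: 12 tert-butyl 2,4-dihydroxy-6-[(Z)-3-iodo-2-methylprop-2-enamido]-3-methyl-5,8-dioxo-5,8-dihydronaphthalene-1-carboxylate, via acid chloride 11 (not isolated)
Conditions: 10, (COCl)2, cat. DMF, CH2Cl2, 0 °C to rt, evaporate; then 9, pyridine, CH2Cl2, 0 °C to rt; NaHCO3, MeOH work-up
Reagents that add atoms: none
Why: Schotten–Baumann-type N-acylation of the amino quinone, in which the two phenols are hydrogen-bonded and doubly ortho-substituted, any aryl ester should be cleaved in the basic methanol work-up, and the Z iodoalkene is untouched.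

Step 6
Reactants: 12 tert-butyl ester amide
Product: 13 2,4-dihydroxy-6-[(Z)-3-iodo-2-methylprop-2-enamido]-3-methyl-5,8-dioxo-5,8-dihydronaphthalene-1-carboxylic acid
Conditions: TFA/CH2Cl2 (1:4), 0 °C to rt
Reagents that add atoms: none
Why: Acidolysis of the tert-butyl ester through the tert-butyl cation should free the acid on a fragment that has no acid-sensitive group.

Step 7
Reactants: 14 (S)-4-benzyl-3-propanoyl-1,3-oxazolidin-2-one; 15 prop-2-enal
Product: 18 (S)-4-benzyl-3-[(2S,3R)-3-hydroxy-2-methylpent-4-enoyl]-1,3-oxazolidin-2-one, via boron enolate 16 (not isolated), via boron aldolate 17 (not isolated)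
Conditions: Bu2BOTf, iPr2NEt, CH2Cl2, −78 °C; 15, −78 to 0 °C; then pH 7 buffer, MeOH, H2O2
Reagents that add atoms: none
Why: Evans syn-aldol reaction in which the (Z)-boron enolate reacts through a Zimmerman–Traxler chair on the face away from the benzyl group, setting C10 and C11 (syn).

Step 8
Reactants: 18 aldol adduct
Product: 19 (2R,3R)-2-methylpent-4-ene-1,3-diol
Conditions: LiBH4, MeOH (1 equiv), THF, 0 °C
Reagents that add atoms: none
Why: Hydride reduction of the imide carbonyl should release the 1,3-diol and the auxiliary without touching the stereocentres.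

Step 9
Reactants: 19 diol
Product: 20 (2R,3R)-2-methylpent-4-ene-1,3-diyl diacetate
Conditions: Ac2O, pyridine, cat. DMAP, CH2Cl2, rt
Reagents that add atoms: acetic anhydride, CC(=O)OC(C)=O
Why: Acetylation of both hydroxyls, of which the secondary acetate becomes C16, C17, O11 and O13 of the ketal and the primary acetate protects O9.

Step 10
Reactants: 20 diacetate
Product: 22 (2S,3R)-2,4-diacetoxy-3-methylbutanoic acid, via aldehyde 21 (not isolated)
Conditions: RuCl3 (2 mol %), NaIO4 (5 equiv), CCl4/MeCN/H2O, rt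
Reagents that add atoms: sodium periodate (oxygen source through RuO4), [Na+].[O-]I(=O)(=O)=O; water, O
Why: RuO4-catalysed oxidative cleavage of the terminal alkene should give the α-acetoxy acid in one operation, since the substrate has no arene or other oxidisable group.

Step 11
Reactants: 22 α-acetoxy acid
Product: 24 (3S,4R)-3,5-diacetoxy-1-diazo-4-methylpentan-2-one, via acid chloride 23 (not isolated)
Conditions: (COCl)2, cat. DMF, CH2Cl2, 0 °C to rt, evaporate; then CH2N2 (3 equiv), Et2O, 0 °C
Reagents that add atoms: diazomethane, C=[N+]=[N-]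
Why: Acylation of diazomethane by the acid chloride (first stage of an Arndt–Eistert sequence) should give the α-diazoketone, and as no base is present C11 should not epimerise.

Step 12
Reactants: 24 α-acetoxy diazoketone; 25 (E)-1,2-bis(phenylsulfonyl)ethene
Product: 27 (R)-2-[1-methyl-4-oxo-6,7-bis(phenylsulfonyl)-2,8-dioxabicyclo[3.2.1]octan-3-yl]propyl acetate (bridgeheads as in the target; side chain exo; sulfonyl groups trans), via carbonyl ylide 26 (not isolated)
Conditions: Rh2(OAc)4 (2 mol %), 25 (3 equiv), 1,2-dichloroethane, 60 °C, slow addition of 24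
Reagents that add atoms: none
Why: The divalent-rhodium carboxylate Rh2(OAc)4 should convert 24 into an electrophilic carbenoid at C13, which is captured by the carbonyl oxygen of the C11 acetate to close the six-membered carbonyl ylide 26 (O-to-C closure giving ring O11–C11–C12–C13–O13–C16); the ylide then adds suprafacially to the electron-poor alkene 25 in a concerted [3+2] cycloaddition that forms C13–C14 and C15–C16 and so closes the five-membered ring O13–C13–C14–C15–C16 last. The closest known reaction type is the Rh2(OAc)4-mediated formation of an ester-carbonyl ylide from an α-diazo carbonyl compound with a pendant acyloxy group followed by dipolar cycloaddition, a sequence that has been used to build 2,8-dioxabicyclo[3.2.1]octane cores. C13 and C16 arise together as bridgeheads, and their configuration is fixed relative to C11 because the dipolarophile should approach the nearly planar ylide on the face opposite the C10 side chain, which leaves that chain equatorial (exo) on the dioxane chair as in the target. The sulfonyl-bearing centres C14 and C15 are trans from the (E)-alkene and are erased later, so regiochemistry and endo/exo selectivity do not matter. The step needs the carbenoid to choose the six-membered ylide with the secondary acetate over the eight-membered mode with the primary acetate, over C–H insertion and over proton transfer within the ylide; the 1,5 placement of the C11 acetate carbonyl, the acetoxy-deactivated C9–H bonds and the ketone-stabilised ylide carbon should secure this, helped by slow addition into excess dipolarophile.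

Step 13
Reactants: 27 cycloadduct ketone
Product: 28 (R)-2-[1-methyl-4-methylidene-6,7-bis(phenylsulfonyl)-2,8-dioxabicyclo[3.2.1]octan-3-yl]propyl acetate
Conditions: Tebbe reagent Cp2Ti(μ-Cl)(μ-CH2)AlMe2 (1.3 equiv), pyridine, THF/toluene, −40 to 0 °C
Reagents that add atoms: Tebbe reagent Cp2Ti(μ-Cl)(μ-CH2)AlMe2 (chloride bridge drawn with formal charges), C[Al-]1(C)C[Ti](C2C=CC=C2)(C2C=CC=C2)[Cl+]1
Why: Tebbe methylenation should convert the hindered α,α'-dioxygenated ketone into the exocyclic alkene under non-basic conditions (no elimination of sulfinate), the ketone reacting faster than the acetate.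

Step 14
Reactants: 28 bis-sulfone
Product: 29 (R)-2-[1-methyl-4-methylidene-2,8-dioxabicyclo[3.2.1]oct-6-en-3-yl]propyl acetate
Conditions: Na(Hg) (6 % Na), NaH2PO4, MeOH/THF, −20 °C
Reagents that add atoms: none
Why: Reductive elimination of the vicinal bis-sulfone (the bis-sulfonylethene serving as an acetylene equivalent) should give the C14=C15 alkene, loss of sulfinate being faster than any loss of alkoxide.

Step 15
Reactants: 29 diene
Product: 30 (R)-2-[(1S,3S,4R,5S)-1,4-dimethyl-2,8-dioxabicyclo[3.2.1]octan-3-yl]propyl acetate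
Conditions: H2 (1 atm), Rh/Al2O3 (5 %), EtOAc, rt
Reagents that add atoms: none
Why: Catalytic hydrogenation of both alkenes should deliver hydrogen to the exocyclic methylene from the face opposite the ethano bridge (the axial direction of the dioxane chair, flanked only by ring oxygens), placing the C12 methyl equatorial as in the target, while Rh/Al2O3 limits hydrogenolysis of the allylic C–O bonds.

Step 16
Reactants: 30 bicyclic acetate
Product: 31 (R)-2-[(1S,3S,4R,5S)-1,4-dimethyl-2,8-dioxabicyclo[3.2.1]octan-3-yl]propan-1-ol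
Conditions: K2CO3 (cat.), MeOH, 0 °C to rt
Reagents that add atoms: none
Why: Base-catalysed methanolysis should remove the primary acetate and leave the ketal untouched.

Step 17
Reactants: 31 alcohol
Product: 32 2-(1,4-dimethyl-2,8-dioxabicyclo[3.2.1]octan-3-yl)propanal (C9 aldehyde; stereocentres as in 31)
Conditions: Dess–Martin periodinane, NaHCO3, CH2Cl2, 0 °C to rt, used crude
Reagents that add atoms: none
Why: Buffered Dess–Martin oxidation should give the α-branched aldehyde without epimerisation at C10.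

Step 18
Reactants: 32 C9 aldehyde
Product: 34 (3R,4R,5R)-5-[(1S,3S,4R,5S)-1,4-dimethyl-2,8-dioxabicyclo[3.2.1]octan-3-yl]-3-methylhex-1-en-4-ol, via borinate 33 (not isolated)
Conditions: (E)-crotyl-B(Ipc)2 [from trans-but-2-ene, n-BuLi, KOtBu, (+)-Ipc2BOMe, BF3·OEt2, THF, −78 °C], −78 °C; then NaOH, H2O2
Reagents that add atoms: (E)-but-2-enyldiisopinocampheylborane of the (+)-Ipc2BOMe series, C/C=C/CB([C@H]1C[C@H]2C[C@@H]([C@@H]1C)C2(C)C)[C@H]1C[C@H]2C[C@@H]([C@@H]1C)C2(C)C
Why: Brown crotylboration, in which the (E)-crotylborane reacts through a chair transition state to give C8/C9 anti and the isopinocampheyl groups should direct addition to the Re face of the aldehyde against its Felkin preference, giving the anti,anti triad C8–C10.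

Step 19
Reactants: 34 homoallylic alcohol
Product: 35 tert-butyldimethylsilyl ether of 34 (C9–OTBS)
Conditions: TBSOTf, 2,6-lutidine, CH2Cl2, −78 to 0 °C
Reagents that add atoms: tert-butyldimethylsilyl trifluoromethanesulfonate, CC(C)(C)[Si](C)(C)OS(=O)(=O)C(F)(F)F
Why: The silyl triflate should silylate the hindered secondary alcohol, protecting O9 through the next aldehyde stage.

Step 20
Reactants: 35 silyl ether
Product: 37 C7 aldehyde (terminal CH=CH2 of 35 replaced by CH=O; other centres as in 35), via ozonide 36 (not isolated)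
Conditions: O3, CH2Cl2, −78 °C; then PPh3, −78 °C to rt
Reagents that add atoms: ozone, [O-][O+]=O
Why: Ozonolysis with reductive work-up should cleave the terminal alkene to the aldehyde, the ketal and silyl ether being inert.

Step 21
Reactants: 37 C7 aldehyde
Product: 39 C4–C17 homoallylic alcohol (terminal alkene C4=C5; C6 methyl and C7 hydroxyl anti; C7 hydroxyl and C8 methyl syn; C9–OTBS), via borinate 38 (not isolated)
Conditions: (E)-crotyl-B(Ipc)2 [from trans-but-2-ene, n-BuLi, KOtBu, (−)-Ipc2BOMe, BF3·OEt2, THF, −78 °C], −78 °C; then NaOH, H2O2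
Reagents that add atoms: (E)-but-2-enyldiisopinocampheylborane of the (−)-Ipc2BOMe series, C/C=C/CB([C@@H]1C[C@@H]2C[C@H]([C@H]1C)C2(C)C)[C@@H]1C[C@@H]2C[C@H]([C@H]1C)C2(C)C
Why: Brown crotylboration in the matched sense, where the chair transition state gives C6/C7 anti and Si-face addition (reagent and Felkin control reinforcing) gives C7/C8 syn.

Step 22
Reactants: 39 terminal alkene
Product: 40 (E)-alkenyl pinacol boronate at C4 (C4=C5 E; other centres as in 39)
Conditions: second-generation Grubbs catalyst RuCl2(=CHPh)(H2IMes)(PCy3) (10 mol %), vinylboronic acid pinacol ester (5 equiv), CH2Cl2, 40 °C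
Reagents that add atoms: 4,4,5,5-tetramethyl-2-vinyl-1,3,2-dioxaborolane, C=CB1OC(C)(C)C(C)(C)O1
Why: Olefin cross-metathesis of the terminal alkene with the vinylboronate should give the (E)-alkenylboronate under thermodynamic control, the free C7 hydroxyl being tolerated.

Step 23
Reactants: 40 alkenyl boronate; 13 iodoacrylamide naphthoquinone acid
Product: 41 9-O-tert-butyldimethylsilyl rifsaliniketal
Conditions: Pd(dppf)Cl2 (10 mol %), AsPh3 (20 mol %), K3PO4 (5 equiv), DMF/H2O, rt; pH 4 buffer work-up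
Reagents that add atoms: none
Why: Suzuki–Miyaura coupling of the (E)-alkenylboronate with the (Z)-alkenyl iodide should proceed with retention at both alkenes to give the (2Z,4E)-dienamide, the acid and phenols being carried as their salts.

Step 24
Reactants: 41 silyl-protected target
Product: 42 rifsaliniketal
Conditions: HF·pyridine, pyridine, THF, 0 °C to rt
Reagents that add atoms: none
Why: Buffered fluoride desilylation should free the C9 hydroxyl without affecting the ketal, the dienamide or the quinone.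

**Compound list**

1 | di-tert-butyl 3-oxopentanedioate | CC(C)(C)OC(=O)CC(=O)CC(=O)OC(C)(C)C | starting material
2 | di-tert-butyl 2-methyl-3-oxopentanedioate (racemic) | CC(C)(C)OC(=O)CC(=O)C(C)C(=O)OC(C)(C)C | intermediate
3 | tert-butyl 5-tert-butoxy-4-methyl-3,5-bis(trimethylsilyloxy)penta-2,4-dienoate | CC(C)(C)OC(=O)C=C(O[Si](C)(C)C)C(C)=C(OC(C)(C)C)O[Si](C)(C)C | intermediate
4 | 2,6-dibromo-1,4-benzoquinone | O=C1C(Br)=CC(=O)C=C1Br | starting material
5 | tert-butyl 4a,6-dibromo-4-tert-butoxy-3-methyl-5,8-dioxo-2,4-bis(trimethylsilyloxy)-1,4,4a,5,8,8a-hexahydronaphthalene-1-carboxylate (Diels–Alder adduct) | CC(C)(C)OC(=O)C1C(O[Si](C)(C)C)=C(C)C(OC(C)(C)C)(O[Si](C)(C)C)C2(Br)C(=O)C(Br)=CC(=O)C12 | intermediate (not isolated)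
6 | tert-butyl 6-bromo-2,4-dihydroxy-3-methyl-5,8-dioxo-5,8-dihydronaphthalene-1-carboxylate | CC(C)(C)OC(=O)c1c(O)c(C)c(O)c2C(=O)C(Br)=CC(=O)c12 | intermediate
7 | tert-butyl 6-azido-2,4-dihydroxy-3-methyl-5,8-dioxo-5,8-dihydronaphthalene-1-carboxylate | CC(C)(C)OC(=O)c1c(O)c(C)c(O)c2C(=O)C(N=[N+]=[N-])=CC(=O)c12 | intermediate (not isolated)
8 | tert-butyl 6-azido-2,4,5,8-tetrahydroxy-3-methylnaphthalene-1-carboxylate | CC(C)(C)OC(=O)c1c(O)c(C)c(O)c2c(O)c(N=[N+]=[N-])cc(O)c12 | intermediate (not isolated)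
9 | tert-butyl 6-amino-2,4-dihydroxy-3-methyl-5,8-dioxo-5,8-dihydronaphthalene-1-carboxylate | CC(C)(C)OC(=O)c1c(O)c(C)c(O)c2C(=O)C(N)=CC(=O)c12 | intermediate
10 | (Z)-3-iodo-2-methylprop-2-enoic acid | C/C(=C/I)C(=O)O | starting material
11 | (Z)-3-iodo-2-methylprop-2-enoyl chloride | C/C(=C/I)C(=O)Cl | intermediate (not isolated)
12 | tert-butyl 2,4-dihydroxy-6-[(Z)-3-iodo-2-methylprop-2-enamido]-3-methyl-5,8-dioxo-5,8-dihydronaphthalene-1-carboxylate | C/C(=C/I)C(=O)NC1=CC(=O)c2c(C(=O)OC(C)(C)C)c(O)c(C)c(O)c2C1=O | intermediate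
13 | 2,4-dihydroxy-6-[(Z)-3-iodo-2-methylprop-2-enamido]-3-methyl-5,8-dioxo-5,8-dihydronaphthalene-1-carboxylic acid | C/C(=C/I)C(=O)NC1=CC(=O)c2c(C(=O)O)c(O)c(C)c(O)c2C1=O | intermediate
14 | (S)-4-benzyl-3-propanoyl-1,3-oxazolidin-2-one | CCC(=O)N1[C@@H](Cc2ccccc2)COC1=O | starting material
15 | prop-2-enal (acrolein) | C=CC=O | starting material
16 | (Z)-dibutylboron enolate of 14 | C/C=C(\OB(CCCC)CCCC)N1[C@@H](Cc2ccccc2)COC1=O | intermediate (not isolated)
17 | dibutylboron aldolate of 18 | O=C1OC[C@H](Cc2ccccc2)N1C(=O)[C@@H](C)[C@H](OB(CCCC)CCCC)C=C | intermediate (not isolated)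
18 | (S)-4-benzyl-3-[(2S,3R)-3-hydroxy-2-methylpent-4-enoyl]-1,3-oxazolidin-2-one | O=C1OC[C@H](Cc2ccccc2)N1C(=O)[C@@H](C)[C@H](O)C=C | intermediate
19 | (2R,3R)-2-methylpent-4-ene-1,3-diol | OC[C@@H](C)[C@H](O)C=C | intermediate
20 | (2R,3R)-2-methylpent-4-ene-1,3-diyl diacetate | CC(=O)OC[C@@H](C)[C@H](OC(C)=O)C=C | intermediate
21 | (2S,3R)-2,4-diacetoxy-3-methylbutanal | CC(=O)OC[C@@H](C)[C@H](OC(C)=O)C=O | intermediate (not isolated)
22 | (2S,3R)-2,4-diacetoxy-3-methylbutanoic acid | CC(=O)OC[C@@H](C)[C@H](OC(C)=O)C(=O)O | intermediate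
23 | (2S,3R)-2,4-diacetoxy-3-methylbutanoyl chloride | CC(=O)OC[C@@H](C)[C@H](OC(C)=O)C(Cl)=O | intermediate (not isolated)
24 | (3S,4R)-3,5-diacetoxy-1-diazo-4-methylpentan-2-one | CC(=O)OC[C@@H](C)[C@H](OC(C)=O)C(=O)C=[N+]=[N-] | intermediate
25 | (E)-1,2-bis(phenylsulfonyl)ethene | O=S(=O)(/C=C/S(=O)(=O)c1ccccc1)c1ccccc1 | starting material
26 | 6-[(R)-1-acetoxypropan-2-yl]-2-methyl-5-oxo-5,6-dihydro-1,3-dioxin-1-ium-4-ide (carbonyl ylide; C11 as in 24) | CC(=O)OC[C@@H](C)[C@@H]1OC(C)=[O+][CH-]C1=O | intermediate (not isolated)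
27 | (R)-2-[1-methyl-4-oxo-6,7-bis(phenylsulfonyl)-2,8-dioxabicyclo[3.2.1]octan-3-yl]propyl acetate (trans-disulfone, mixture at C14/C15) | CC(=O)OC[C@@H](C)[C@@H]1O[C@@]2(C)C(S(=O)(=O)c3ccccc3)C(S(=O)(=O)c3ccccc3)[C@H](O2)C1=O | intermediate
28 | (R)-2-[1-methyl-4-methylidene-6,7-bis(phenylsulfonyl)-2,8-dioxabicyclo[3.2.1]octan-3-yl]propyl acetate | CC(=O)OC[C@@H](C)[C@@H]1O[C@@]2(C)C(S(=O)(=O)c3ccccc3)C(S(=O)(=O)c3ccccc3)[C@H](O2)C1=C | intermediate
29 | (R)-2-[1-methyl-4-methylidene-2,8-dioxabicyclo[3.2.1]oct-6-en-3-yl]propyl acetate | CC(=O)OC[C@@H](C)[C@@H]1O[C@@]2(C)C=C[C@H](O2)C1=C | intermediate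
30 | (R)-2-[(1S,3S,4R,5S)-1,4-dimethyl-2,8-dioxabicyclo[3.2.1]octan-3-yl]propyl acetate | CC(=O)OC[C@@H](C)[C@@H]1O[C@@]2(C)CC[C@H](O2)[C@H]1C | intermediate
31 | (R)-2-[(1S,3S,4R,5S)-1,4-dimethyl-2,8-dioxabicyclo[3.2.1]octan-3-yl]propan-1-ol | OC[C@@H](C)[C@@H]1O[C@@]2(C)CC[C@H](O2)[C@H]1C | intermediate
32 | 2-(1,4-dimethyl-2,8-dioxabicyclo[3.2.1]octan-3-yl)propanal (stereocentres as in 31) | O=C[C@@H](C)[C@@H]1O[C@@]2(C)CC[C@H](O2)[C@H]1C | intermediate
33 | diisopinocampheylborinate of 34 (isopinocampheyl groups of the (+)-Ipc2BOMe series) | C=C[C@@H](C)[C@@H](OB([C@H]3C[C@H]4C[C@@H]([C@@H]3C)C4(C)C)[C@H]3C[C@H]4C[C@@H]([C@@H]3C)C4(C)C)[C@@H](C)[C@@H]1O[C@@]2(C)CC[C@H](O2)[C@H]1C | intermediate (not isolated)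
34 | (3R,4R,5R)-5-[(1S,3S,4R,5S)-1,4-dimethyl-2,8-dioxabicyclo[3.2.1]octan-3-yl]-3-methylhex-1-en-4-ol | C=C[C@@H](C)[C@@H](O)[C@@H](C)[C@@H]1O[C@@]2(C)CC[C@H](O2)[C@H]1C | intermediate
35 | tert-butyldimethylsilyl ether of 34 (C9–OTBS) | C=C[C@@H](C)[C@@H](O[Si](C)(C)C(C)(C)C)[C@@H](C)[C@@H]1O[C@@]2(C)CC[C@H](O2)[C@H]1C | intermediate
36 | 1,2,4-trioxolane (ozonide) of 35 | C1OOC(O1)[C@@H](C)[C@@H](O[Si](C)(C)C(C)(C)C)[C@@H](C)[C@@H]2O[C@@]3(C)CC[C@H](O3)[C@H]2C | intermediate (not isolated)
37 | C7 aldehyde: 4-(1,4-dimethyl-2,8-dioxabicyclo[3.2.1]octan-3-yl)-2-methyl-3-(tert-butyldimethylsilyloxy)pentanal (centres as in 35) | O=C[C@@H](C)[C@@H](O[Si](C)(C)C(C)(C)C)[C@@H](C)[C@@H]1O[C@@]2(C)CC[C@H](O2)[C@H]1C | intermediate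
38 | diisopinocampheylborinate of 39 (isopinocampheyl groups of the (−)-Ipc2BOMe series) | C=C[C@H](C)[C@H](OB([C@@H]3C[C@@H]4C[C@H]([C@H]3C)C4(C)C)[C@@H]3C[C@@H]4C[C@H]([C@H]3C)C4(C)C)[C@@H](C)[C@@H](O[Si](C)(C)C(C)(C)C)[C@@H](C)[C@@H]1O[C@@]2(C)CC[C@H](O2)[C@H]1C | intermediate (not isolated)
39 | C4–C17 homoallylic alcohol (C4=C5 terminal alkene, C7–OH free, C9–OTBS) | C=C[C@H](C)[C@H](O)[C@@H](C)[C@@H](O[Si](C)(C)C(C)(C)C)[C@@H](C)[C@@H]1O[C@@]2(C)CC[C@H](O2)[C@H]1C | intermediate
40 | (E)-C4 alkenyl pinacol boronate of the C4–C17 chain | CC1(C)OB(/C=C/[C@H](C)[C@H](O)[C@@H](C)[C@@H](O[Si](C)(C)C(C)(C)C)[C@@H](C)[C@@H]2O[C@@]3(C)CC[C@H](O3)[C@H]2C)OC1(C)C | intermediate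
41 | 9-O-tert-butyldimethylsilyl rifsaliniketal | C/C(=C/C=C/[C@H](C)[C@H](O)[C@@H](C)[C@@H](O[Si](C)(C)C(C)(C)C)[C@@H](C)[C@@H]1O[C@@]2(C)CC[C@H](O2)[C@H]1C)C(=O)NC1=CC(=O)c2c(C(=O)O)c(O)c(C)c(O)c2C1=O | intermediate
42 | rifsaliniketal | C/C(=C/C=C/[C@H](C)[C@H](O)[C@@H](C)[C@@H](O)[C@@H](C)[C@@H]1O[C@@]2(C)CC[C@H](O2)[C@H]1C)C(=O)NC1=CC(=O)c2c(C(=O)O)c(O)c(C)c(O)c2C1=O | target

**Totals and risks**

Total step count: 24. Longest linear sequence: 18 steps (steps 7 to 24); the naphthoquinone branch (steps 1 to 6) joins at step 23.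

Steps most likely to fail:

Step 12. The carbenoid may be diverted into C–H insertion, Wolff rearrangement or dimerisation, or the ylide may collapse by proton transfer from its methyl group or lose configuration at C11 before it meets the dipolarophile. The fallback sets out from diol 19 and comes back at alcohol 31, building the ketal by carbonyl chemistry instead of cycloaddition. Diol 19 is silylated at the primary hydroxyl (TBDPSCl, imidazole) to the mono-silyl ether F1, dihydroxylated (OsO4, NMO) to the triol F2 and cleaved (NaIO4) to the α-methyl aldehyde F3. Felkin-matched (E)-crotylboration with the reagent from (+)-Ipc2BOMe should give the homoallylic alcohol F4. Wacker oxidation (PdCl2, CuCl, O2, DMF/H2O) gives the β-hydroxy methyl ketone F5, whose dianion (LDA, 2.2 equiv, −78 °C) is allylated at the methyl group with allyl bromide to the β-hydroxy ketone F6. Hydroxyl-directed reduction with Me4NBH(OAc)3 should give the 1,3-anti diol F7. A second Wacker oxidation with ketalisation in the same flask should close both rings to the bicyclic ketal silyl ether F8, and TBAF then gives 31.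

Step 23. The chelating hydroxy-quinone acid may deactivate the Pd(dppf)Cl2 catalyst, and the acylamino-quinone may be cleaved under the aqueous base. The fallback sets out from boronate 40 and comes back at 41, making the aryl C–N bond last. Acid 10 is converted through its chloride 11 and NH3 into (Z)-3-iodo-2-methylprop-2-enamide F10. Suzuki coupling of 40 with F10 (Pd(dppf)Cl2, K3PO4) should give the primary dienamide F11. Ester 6 is cleaved with TFA to the bromoquinone acid F12, and amidation of F12 with F11 catalysed by Pd2(dba)3 and Xantphos (Cs2CO3, dioxane) should give 41.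

Step 18. Facial selectivity may be poor in this mismatched crotylboration, and the α-branched aldehyde may epimerise during the slow addition. The fallback sets out from aldehyde 32 and comes back at 34. The chiral allenylzinc reagent made from (S)-but-3-yn-2-yl methanesulfonate (Pd(OAc)2, PPh3, Et2Zn, THF, −20 °C) should add with reagent control to give the anti,anti homopropargylic alcohol F9, and semi-hydrogenation (H2, Pd/CaCO3 poisoned with Pb(OAc)2, quinoline) then gives 34.

**Further compounds**

F1 | step 12 | (2R,3R)-1-(tert-butyldiphenylsilyloxy)-2-methylpent-4-en-3-ol | CC(C)(C)[Si](c1ccccc1)(c1ccccc1)OC[C@@H](C)[C@H](O)C=C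
F2 | step 12 | 5-(tert-butyldiphenylsilyloxy)-4-methylpentane-1,2,3-triol (C3, C4 as in F1; C2 mixture) | CC(C)(C)[Si](c1ccccc1)(c1ccccc1)OC[C@@H](C)[C@H](O)C(O)CO
F3 | step 12 | (R)-3-(tert-butyldiphenylsilyloxy)-2-methylpropanal | CC(C)(C)[Si](c1ccccc1)(c1ccccc1)OC[C@@H](C)C=O
F4 | step 12 | 1-(tert-butyldiphenylsilyloxy)-2,4-dimethylhex-5-en-3-ol (C10/C11 syn, C11/C12 anti) | CC(C)(C)[Si](c1ccccc1)(c1ccccc1)OC[C@@H](C)[C@H](O)[C@H](C)C=C
F5 | step 12 | 6-(tert-butyldiphenylsilyloxy)-4-hydroxy-3,5-dimethylhexan-2-one | CC(C)(C)[Si](c1ccccc1)(c1ccccc1)OC[C@@H](C)[C@H](O)[C@H](C)C(C)=O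
F6 | step 12 | 9-(tert-butyldiphenylsilyloxy)-7-hydroxy-6,8-dimethylnon-1-en-5-one | CC(C)(C)[Si](c1ccccc1)(c1ccccc1)OC[C@@H](C)[C@H](O)[C@H](C)C(=O)CCC=C
F7 | step 12 | 9-(tert-butyldiphenylsilyloxy)-6,8-dimethylnon-1-ene-5,7-diol (1,3-anti diol) | CC(C)(C)[Si](c1ccccc1)(c1ccccc1)OC[C@@H](C)[C@H](O)[C@H](C)[C@@H](O)CCC=C
F8 | step 12 | tert-butyldiphenylsilyl ether of 31 | CC(C)(C)[Si](c1ccccc1)(c1ccccc1)OC[C@@H](C)[C@@H]1O[C@@]2(C)CC[C@H](O2)[C@H]1C
F9 | step 18 | 5-(1,4-dimethyl-2,8-dioxabicyclo[3.2.1]octan-3-yl)-3-methylhex-1-yn-4-ol (centres as in 34) | C#C[C@@H](C)[C@@H](O)[C@@H](C)[C@@H]1O[C@@]2(C)CC[C@H](O2)[C@H]1C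
F10 | step 23 | (Z)-3-iodo-2-methylprop-2-enamide | C/C(=C/I)C(N)=O
F11 | step 23 | (2Z,4E)-primary dienamide of the C1–C17 chain with C9–OTBS | C/C(=C/C=C/[C@H](C)[C@H](O)[C@@H](C)[C@@H](O[Si](C)(C)C(C)(C)C)[C@@H](C)[C@@H]1O[C@@]2(C)CC[C@H](O2)[C@H]1C)C(N)=O
F12 | step 23 | 6-bromo-2,4-dihydroxy-3-methyl-5,8-dioxo-5,8-dihydronaphthalene-1-carboxylic acid | O=C(O)c1c(O)c(C)c(O)c2C(=O)C(Br)=CC(=O)c12
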